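The target is one oxolane ring, O1–C2(H)(3,4-dihydroxyphenyl)–C3(H)(C9H2OH)–C4(OH)(3,4-dimethoxybenzyl)–C5H2, with aryl, hydroxymethyl and hydroxyl all on one face.
Feature used: C2 is a benzylic carbon at the aldehyde (acetal) level between O1 and C3, and C9 can be carried as a vinyl group, so O1–C2 and C2–C3 are cut together to give an aryl aldehyde and an acyclic C5 silyl ether that holds C4 and a (Z)-allylsilane at C3.
The only ring is closed in that one step (condensation at O1, allylsilane capture at C2), which also sets C2 and C3 under the control of C4.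
C4 is set earlier by Sharpless epoxidation of mono-benzylated 2-methylidenepropane-1,3-diol and opening of the epoxide CH2 with the aryl Grignard reagent; the benzyloxymethyl arm then becomes the aldehyde for a Z-selective Wittig reaction.
After ring closure the vinyl group is cut down to C9H2OH, and the silyl and benzyl groups are removed.
Key step: step 9

Remark: the ring numbering O1, C2 (aryl), C3 (C9 substituent), C4 (oxygen and 3,4-dimethoxybenzyl), C5 is kept in all names; read this way the target SMILES is (2R,3R,4R).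
Remark: the face sense of the epoxidation in step 2 is taken from the established course with simple primary allylic alcohols (L-(+)-tartrate turns (E)-hex-2-en-1-ol into its (2S,3S)-epoxy alcohol); 2-methylidenepropane-1,3-diol and D-(−)-diethyl tartrate are taken as commercial.

Step 1
Reactants: 1 2-methylidenepropane-1,3-diol
Product: 2 2-[(benzyloxy)methyl]prop-2-en-1-ol
Conditions: BnBr (1.05 equiv), Ag2O (1.5 equiv), CH2Cl2, rt
Reagents that add atoms: benzyl bromide, BrCc1ccccc1
Why: Ag2O-mediated Williamson etherification of a symmetric diol should stop at the monoether, because the silver-bound diol is alkylated once and the product binds silver less well; no stereocentre is formed, and a benzyl group (unlike a silyl group) cannot migrate between the two arms later.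

Step 2
Reactants: 2 2-[(benzyloxy)methyl]prop-2-en-1-ol
Product: 3 (R)-{2-[(benzyloxy)methyl]oxiran-2-yl}methanol
Conditions: Ti(OiPr)4 (10 mol %), D-(−)-diethyl tartrate (12 mol %), t-BuOOH (2 equiv), 4 Å molecular sieves, CH2Cl2, −20 °C
Reagents that add atoms: tert-butyl hydroperoxide, CC(C)(C)OO
Why: Sharpless asymmetric epoxidation of a 2-substituted allylic alcohol; the D-(−)-tartrate catalyst delivers oxygen to the face opposite to that used by L-(+)-tartrate (the sense that converts (E)-hex-2-en-1-ol into its (2R,3R)-epoxy alcohol), which should set the quaternary epoxide carbon as R.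

Step 3
Reactants: 3 (R)-{2-[(benzyloxy)methyl]oxiran-2-yl}methanol, 4 4-bromo-1,2-dimethoxybenzene
Product: 6 (S)-2-[(benzyloxy)methyl]-3-(3,4-dimethoxyphenyl)propane-1,2-diol, via aryl Grignard reagent 5 (not isolated)
Conditions: 4, Mg, THF, 40 °C; then 3 added to 5 (3 equiv) and CuI (10 mol %), THF, −30 → 0 °C; aq NH4Cl
Reagents that add atoms: none
Why: Copper-catalysed Grignard opening of a 2,2-disubstituted epoxide goes by SN2 attack at the unsubstituted CH2, so the 3,4-dimethoxybenzyl group is installed while the C–O bond of the quaternary carbon, and with it the configuration, is untouched (one equivalent of 5 is used up by the hydroxyl proton, and Payne rearrangement of the alkoxide is degenerate for this substrate).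

Step 4
Reactants: 6 (S)-2-[(benzyloxy)methyl]-3-(3,4-dimethoxyphenyl)propane-1,2-diol
Product: 7 (R)-1-(benzyloxy)-2-(3,4-dimethoxybenzyl)-2,3-bis(triethylsilyloxy)propane
Conditions: Et3SiOTf (2.5 equiv), 2,6-lutidine (4 equiv), CH2Cl2, −78 → 0 °C
Reagents that add atoms: triethylsilyl trifluoromethanesulfonate, CC[Si](CC)(CC)OS(=O)(=O)C(F)(F)F
Why: A silyl triflate with 2,6-lutidine silylates the hindered tertiary as well as the primary hydroxyl, which gives in one operation the primary silyl ether that later acts as the O1 nucleophile and a fluoride-labile protecting group on the C4 oxygen.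

Step 5
Reactants: 7 (R)-1-(benzyloxy)-2-(3,4-dimethoxybenzyl)-2,3-bis(triethylsilyloxy)propane
Product: 8 (R)-2-(3,4-dimethoxybenzyl)-2,3-bis(triethylsilyloxy)propan-1-ol
Conditions: H2 (1 atm), 10% Pd/C, EtOAc, rt
Reagents that add atoms: none
Why: Hydrogenolysis of the alkyl benzyl ether over Pd/C in ethyl acetate is neutral, so the triethylsilyl ethers should stay in place and cannot migrate between the two oxygenated arms (which would erase the stereocentre), and it frees the one primary hydroxyl whose carbon becomes C3.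

Step 6
Reactants: 8 (R)-2-(3,4-dimethoxybenzyl)-2,3-bis(triethylsilyloxy)propan-1-ol
Product: 9 (S)-2-(3,4-dimethoxybenzyl)-2,3-bis(triethylsilyloxy)propanal
Conditions: Dess–Martin periodinane (1.3 equiv), pyridine (3 equiv), CH2Cl2, 0 °C → rt
Reagents that add atoms: none
Why: Buffered Dess–Martin oxidation of a primary alcohol to the aldehyde is mild enough for both silyl ethers, and the aldehyde has no α-hydrogen, so it can neither enolise nor racemise.

Step 7
Reactants: 10 methyltriphenylphosphonium bromide, 11 (iodomethyl)trimethylsilane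
Product: 13 triphenyl[2-(trimethylsilyl)ethyl]phosphonium iodide, via methylidenetriphenylphosphorane 12 (not isolated)
Conditions: 10, n-BuLi (1.0 equiv), THF, 0 °C; then 11, 0 °C → rt; filtration
Reagents that add atoms: none
Why: C-Alkylation of the non-stabilised methylide with the reactive primary iodide is the established way to this β-silyl phosphonium salt, which should precipitate from THF and be collected free of lithium salts.

Step 8
Reactants: 9 (S)-2-(3,4-dimethoxybenzyl)-2,3-bis(triethylsilyloxy)propanal, 13 triphenyl[2-(trimethylsilyl)ethyl]phosphonium iodide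
Product: 15 (R,Z)-2-(3,4-dimethoxybenzyl)-1,2-bis(triethylsilyloxy)-5-(trimethylsilyl)pent-3-ene, via silylethylidene ylide 14 (not isolated)
Conditions: 13 (1.3 equiv), NaN(SiMe3)2 (1.25 equiv), THF, −78 → 0 °C; then 9, −78 °C → rt
Reagents that add atoms: none
Why: Wittig olefination with a non-stabilised ylide under lithium-free conditions passes through the kinetic cis-oxaphosphetane and should give the (Z)-allylsilane; the quaternary stereocentre takes no part.

Step 9
Reactants: 15 (R,Z)-2-(3,4-dimethoxybenzyl)-1,2-bis(triethylsilyloxy)-5-(trimethylsilyl)pent-3-ene, 16 3,4-bis(benzyloxy)benzaldehyde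
Product: 18 (2R,3R,4R)-2-[3,4-bis(benzyloxy)phenyl]-4-(3,4-dimethoxybenzyl)-4-(triethylsilyloxy)-3-vinyloxolane, via oxocarbenium triflate 17 (not isolated)
Conditions: 16 (1.3 equiv), Me3SiOTf (0.3 equiv), 2,6-di-tert-butyl-4-methylpyridine (0.3 equiv), CH2Cl2, −78 °C; Et3N, −78 °C
Reagents that add atoms: none
Why: Me3SiOTf activates aldehyde 16, the primary triethylsilyl ether oxygen of 15 adds to it and the two silyl groups leave as Et3SiOSiMe3, which forms the O1–C2 bond and the (E)-oxocarbenium ion 17; the γ-carbon of the allylsilane then attacks C2 anti to silicon (C2–C3 bond), and loss of Me3Si from the β-silyl cation leaves the 3-vinyl group and regenerates Me3SiOTf. The closest known reaction is the Lewis acid-mediated condensation of aldehydes with 5-silylpent-3-en-1-ol derivatives (intramolecular Sakurai or silyl-Prins cyclisation), which gives 2,3-cis-3-vinyloxolanes. The oxolane closes 5-endo-trig with respect to the C=O+ bond, both atoms of which end in the ring, and 5-exo with respect to the alkene, a mode that oxocarbenium ions follow readily. C2 is controlled by the E geometry of 17 (aryl pseudo-equatorial) together with a synclinal arrangement of C=O+ and C=C in the envelope transition state, which should place the aryl group and the future vinyl carbon on the same face (2,3-cis). C3 is controlled by the C4 stereocentre: the tether holds C5 perpendicular to the alkene plane, and of the two other C4 substituents the C–OSiEt3 bond should take the inside position next to the cis CH2SiMe3 group (less A(1,3) strain, inside-alkoxy preference) while the bulkier 3,4-dimethoxybenzyl group points outside, so that the vinyl group ends cis to the silyloxy group. The step needs kinetic control; the (Z)-allylsilane and the size difference at C4 are the substrate elements that secure it, supported by −78 °C, sub-stoichiometric Me3SiOTf, a hindered pyridine that keeps triflic acid from the allylsilane and a cold amine quench against re-ionisation at the benzylic C2–O1 bond.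

Step 10
Reactants: 18 (2R,3R,4R)-2-[3,4-bis(benzyloxy)phenyl]-4-(3,4-dimethoxybenzyl)-4-(triethylsilyloxy)-3-vinyloxolane
Product: 20 [(2R,3R,4R)-2-[3,4-bis(benzyloxy)phenyl]-4-(3,4-dimethoxybenzyl)-4-(triethylsilyloxy)oxolan-3-yl]methanol, via aldehyde 19 (not isolated)
Conditions: OsO4 (2 mol %), NaIO4 (4 equiv), 2,6-lutidine (2 equiv), 1,4-dioxane/H2O 3:1, rt; then NaBH4, MeOH, 0 °C, same flask
Reagents that add atoms: sodium periodate, [Na+].[O-]I(=O)(=O)=O (its oxygen is passed on by OsO4 and ends as the C9 oxygen)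
Why: Lemieux–Johnson cleavage of the only alkene (osmylation, then periodate scission of the diol) gives aldehyde 19, which is reduced by NaBH4 in the same flask before the epimerisable C3 centre or the β-silyloxy group can react; 2,6-lutidine keeps the medium near neutral and C2, C3 and C4 are untouched.

Step 11
Reactants: 20 [(2R,3R,4R)-2-[3,4-bis(benzyloxy)phenyl]-4-(3,4-dimethoxybenzyl)-4-(triethylsilyloxy)oxolan-3-yl]methanol
Product: 21 (2R,3R,4R)-2-[3,4-bis(benzyloxy)phenyl]-4-(3,4-dimethoxybenzyl)-3-(hydroxymethyl)oxolan-4-ol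
Conditions: Bu4NF (1.5 equiv), THF, 0 °C → rt; aq NH4Cl
Reagents that add atoms: none
Why: Fluoride cleaves the tertiary triethylsilyl ether through the strong Si–F bond under non-acidic conditions that cannot ionise the benzylic C2–O1 bond, and the aryl benzyl ethers are inert to it.

Step 12
Reactants: 21 (2R,3R,4R)-2-[3,4-bis(benzyloxy)phenyl]-4-(3,4-dimethoxybenzyl)-3-(hydroxymethyl)oxolan-4-ol
Product: 22 (2R,3R,4R)-2-(3,4-dihydroxyphenyl)-4-(3,4-dimethoxybenzyl)-3-(hydroxymethyl)oxolan-4-ol
Conditions: H2 (1 atm), 10% Pd/C, EtOAc/MeOH 4:1, rt, stopped at full debenzylation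
Reagents that add atoms: none
Why: Hydrogenolysis of aryl benzyl ethers over Pd/C is much faster than cleavage of the dialkyl benzylic C2–O1 ether, so a reaction stopped once both benzyl groups are gone should give the catechol with all three stereocentres intact.

Compound list
1 | 2-methylidenepropane-1,3-diol | C=C(CO)CO | starting material
2 | 2-[(benzyloxy)methyl]prop-2-en-1-ol | C=C(CO)COCc1ccccc1 | intermediate
3 | (R)-{2-[(benzyloxy)methyl]oxiran-2-yl}methanol | OC[C@]1(COCc2ccccc2)CO1 | intermediate
4 | 4-bromo-1,2-dimethoxybenzene | COc1ccc(Br)cc1OC | starting material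
5 | (3,4-dimethoxyphenyl)magnesium bromide | COc1ccc([Mg]Br)cc1OC | intermediate
6 | (S)-2-[(benzyloxy)methyl]-3-(3,4-dimethoxyphenyl)propane-1,2-diol | OC[C@@](O)(Cc1ccc(OC)c(OC)c1)COCc1ccccc1 | intermediate
7 | (R)-1-(benzyloxy)-2-(3,4-dimethoxybenzyl)-2,3-bis(triethylsilyloxy)propane | CC[Si](CC)(CC)OC[C@@](O[Si](CC)(CC)CC)(Cc1ccc(OC)c(OC)c1)COCc1ccccc1 | intermediate
8 | (R)-2-(3,4-dimethoxybenzyl)-2,3-bis(triethylsilyloxy)propan-1-ol | CC[Si](CC)(CC)OC[C@@](O[Si](CC)(CC)CC)(Cc1ccc(OC)c(OC)c1)CO | intermediate
9 | (S)-2-(3,4-dimethoxybenzyl)-2,3-bis(triethylsilyloxy)propanal | CC[Si](CC)(CC)OC[C@@](O[Si](CC)(CC)CC)(Cc1ccc(OC)c(OC)c1)C=O | intermediate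
10 | methyltriphenylphosphonium bromide | C[P+](c1ccccc1)(c1ccccc1)c1ccccc1.[Br-] | starting material
11 | (iodomethyl)trimethylsilane | C[Si](C)(C)CI | starting material
12 | methylidenetriphenylphosphorane | C=P(c1ccccc1)(c1ccccc1)c1ccccc1 | intermediate
13 | triphenyl[2-(trimethylsilyl)ethyl]phosphonium iodide | C[Si](C)(C)CC[P+](c1ccccc1)(c1ccccc1)c1ccccc1.[I-] | intermediate
14 | triphenyl[2-(trimethylsilyl)ethylidene]phosphorane | C[Si](C)(C)CC=P(c1ccccc1)(c1ccccc1)c1ccccc1 | intermediate
15 | (R,Z)-2-(3,4-dimethoxybenzyl)-1,2-bis(triethylsilyloxy)-5-(trimethylsilyl)pent-3-ene | CC[Si](CC)(CC)OC[C@@](O[Si](CC)(CC)CC)(Cc1ccc(OC)c(OC)c1)/C=C\C[Si](C)(C)C | intermediate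
16 | 3,4-bis(benzyloxy)benzaldehyde | O=Cc1ccc(OCc2ccccc2)c(OCc2ccccc2)c1 | starting material
17 | (E)-[3,4-bis(benzyloxy)benzylidene][(R,Z)-2-(3,4-dimethoxybenzyl)-2-(triethylsilyloxy)-5-(trimethylsilyl)pent-3-enyl]oxonium trifluoromethanesulfonate | C(c1ccccc1)Oc1ccc(/C=[O+]/C[C@@](O[Si](CC)(CC)CC)(Cc2ccc(OC)c(OC)c2)/C=C\C[Si](C)(C)C)cc1OCc1ccccc1.[O-]S(=O)(=O)C(F)(F)F | intermediate
18 | (2R,3R,4R)-2-[3,4-bis(benzyloxy)phenyl]-4-(3,4-dimethoxybenzyl)-4-(triethylsilyloxy)-3-vinyloxolane (aryl, vinyl and silyloxy all cis) | COc1ccc(C[C@]2(O[Si](CC)(CC)CC)CO[C@@H](c3ccc(OCc4ccccc4)c(OCc4ccccc4)c3)[C@H]2C=C)cc1OC | intermediate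
19 | (2R,3R,4R)-2-[3,4-bis(benzyloxy)phenyl]-4-(3,4-dimethoxybenzyl)-4-(triethylsilyloxy)oxolane-3-carbaldehyde | COc1ccc(C[C@]2(O[Si](CC)(CC)CC)CO[C@@H](c3ccc(OCc4ccccc4)c(OCc4ccccc4)c3)[C@H]2C=O)cc1OC | intermediate
20 | [(2R,3R,4R)-2-[3,4-bis(benzyloxy)phenyl]-4-(3,4-dimethoxybenzyl)-4-(triethylsilyloxy)oxolan-3-yl]methanol | COc1ccc(C[C@]2(O[Si](CC)(CC)CC)CO[C@@H](c3ccc(OCc4ccccc4)c(OCc4ccccc4)c3)[C@H]2CO)cc1OC | intermediate
21 | (2R,3R,4R)-2-[3,4-bis(benzyloxy)phenyl]-4-(3,4-dimethoxybenzyl)-3-(hydroxymethyl)oxolan-4-ol | COc1ccc(C[C@]2(O)CO[C@@H](c3ccc(OCc4ccccc4)c(OCc4ccccc4)c3)[C@H]2CO)cc1OC | intermediate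
22 | (2R,3R,4R)-2-(3,4-dihydroxyphenyl)-4-(3,4-dimethoxybenzyl)-3-(hydroxymethyl)oxolan-4-ol (aryl, hydroxymethyl and hydroxyl all cis) | COc1ccc(C[C@]2(O)CO[C@@H](c3ccc(O)c(O)c3)[C@H]2CO)cc1OC | target

Total step count: 12
Longest linear sequence: 11 steps (steps 1 to 6 and 8 to 12, from 1); step 7 is a one-step side branch.

Steps most likely to fail

Step 9. The Lewis acid may ionise the tertiary allylic silyl ether, with loss of the silyloxy group and of Me3Si to a diene. The oxocarbenium ion may also be trapped by the neighbouring tertiary silyl ether oxygen as a 2-aryl-1,3-dioxolane, and face selectivity may drop if the condensation needs warming. The fallback makes the same cation from an isolated precursor instead of by intermolecular condensation. It sets out from 15: the primary triethylsilyl ether alone is cleaved (pyridinium p-toluenesulfonate, MeOH/CH2Cl2, 0 °C) to the primary alcohol F1, which is esterified with 3,4-bis(benzyloxy)benzoic acid (EDC, DMAP, CH2Cl2) to the 3,4-bis(benzyloxy)benzoate F2. Reductive acetylation of the ester (iBu2AlH, −78 °C; then Ac2O, pyridine, DMAP) should give the α-acetoxy ether F3. BF3·OEt2 in CH2Cl2 at −78 °C ionises F3 to the oxocarbenium ion with no free aldehyde or silyl triflate in the flask, and allylsilane capture brings the route back at 18.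

Step 10. The all-cis aldehyde may epimerise at C3 or undergo β-elimination (loss of the C4 silyloxy group or opening at C2–O1) during the slow periodate cleavage at room temperature. The fallback sets out from 18: ozone in CH2Cl2 at −78 °C, with Sudan Red 7B as end-point indicator to spare the electron-rich arenes, should give the ozonide F4. F4 is reduced in the cold by NaBH4 after addition of MeOH, so that the free aldehyde never accumulates; the route is rejoined at 20.

Step 12. Hydrogenation may run on, with hydrogenolytic opening of the benzylic C2–O1 bond once the para-hydroxyl is free, or C2 may epimerise on the catalyst. The fallback avoids hydrogenation by carrying the catechol as silyl ethers. It sets out from 15, which is condensed under the conditions of step 9 with 3,4-bis(tert-butyldimethylsilyloxy)benzaldehyde F5 (from 3,4-dihydroxybenzaldehyde, t-BuMe2SiCl, imidazole, DMF) to give the silyl-protected oxolane F6. Cleavage and reduction as in step 10 give the primary alcohol F7. One buffered fluoride treatment (HF·pyridine, pyridine, THF, 0 °C → rt) removes all three silyl groups and arrives directly at 22.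

Further compounds
F1 | step 9 | (R,Z)-2-(3,4-dimethoxybenzyl)-2-(triethylsilyloxy)-5-(trimethylsilyl)pent-3-en-1-ol | OC[C@@](O[Si](CC)(CC)CC)(Cc1ccc(OC)c(OC)c1)/C=C\C[Si](C)(C)C
F2 | step 9 | (R,Z)-2-(3,4-dimethoxybenzyl)-2-(triethylsilyloxy)-5-(trimethylsilyl)pent-3-enyl 3,4-bis(benzyloxy)benzoate | O=C(OC[C@@](O[Si](CC)(CC)CC)(Cc1ccc(OC)c(OC)c1)/C=C\C[Si](C)(C)C)c1ccc(OCc2ccccc2)c(OCc2ccccc2)c1
F3 | step 9 | [3,4-bis(benzyloxy)phenyl][(R,Z)-2-(3,4-dimethoxybenzyl)-2-(triethylsilyloxy)-5-(trimethylsilyl)pent-3-enyloxy]methyl acetate (both epimers at the acetal carbon) | CC(=O)OC(OC[C@@](O[Si](CC)(CC)CC)(Cc1ccc(OC)c(OC)c1)/C=C\C[Si](C)(C)C)c1ccc(OCc2ccccc2)c(OCc2ccccc2)c1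
F4 | step 10 | 1,2,4-trioxolane (ozonide) formed at the vinyl group of 18, ring stereocentres as in 18 | COc1ccc(C[C@]2(O[Si](CC)(CC)CC)CO[C@@H](c3ccc(OCc4ccccc4)c(OCc4ccccc4)c3)[C@H]2C2OCOO2)cc1OC
F5 | step 12 | 3,4-bis(tert-butyldimethylsilyloxy)benzaldehyde | O=Cc1ccc(O[Si](C)(C)C(C)(C)C)c(O[Si](C)(C)C(C)(C)C)c1
F6 | step 12 | (2R,3R,4R)-2-[3,4-bis(tert-butyldimethylsilyloxy)phenyl]-4-(3,4-dimethoxybenzyl)-4-(triethylsilyloxy)-3-vinyloxolane | COc1ccc(C[C@]2(O[Si](CC)(CC)CC)CO[C@@H](c3ccc(O[Si](C)(C)C(C)(C)C)c(O[Si](C)(C)C(C)(C)C)c3)[C@H]2C=C)cc1OC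
F7 | step 12 | [(2R,3R,4R)-2-[3,4-bis(tert-butyldimethylsilyloxy)phenyl]-4-(3,4-dimethoxybenzyl)-4-(triethylsilyloxy)oxolan-3-yl]methanol | COc1ccc(C[C@]2(O[Si](CC)(CC)CC)CO[C@@H](c3ccc(O[Si](C)(C)C(C)(C)C)c(O[Si](C)(C)C(C)(C)C)c3)[C@H]2CO)cc1OC
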